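Ring B of this ent-labdane holds four contiguous stereocentres: C5, quaternary C10 (bearing methyl C20), C9 and C8. With a C6=C7 double bond added it is a cyclohexene, so C5–C10 and C8–C9 are disconnected together. In the forward direction, one intramolecular Diels–Alder reaction of an open chain closes ring B by cycloaddition and ring A through the C1–C4 tether. It sets C5, C8, C9 and C10 from the single C3 carbinol centre. The precursor joins a methyl (E)-3-methylenoate (C9=C10, ester carbon C11) through C1–C4 (C3 silyl ether, C4 gem-dimethyl) to an (E,E)-dienyl pivalate (C5=C6–C7=C8–O). C8 is later re-set by equatorial addition of C17 to the ketone.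

Key step: step 8

Remark: labdane numbering (C1–C20) is used for every compound; the target SMILES is read as the ent-labdane (3R,5S,8R,9S,10R,13Z) with a trans-decalin, equatorial 3-OH, axial 8-OH cis to C20 and equatorial C17 aldehyde, and commercial methyl geranate is taken as the pure (2E) isomer.

Step 1
Reactants: 1 methyl geranate
Product: 3 methyl (2E)-3-methyl-6-oxohex-2-enoate, via secondary ozonide 2 (not isolated)
Conditions: O3 (1 equiv, Sudan Red 7B end point), CH2Cl2, −78 °C; then Me2S, −78 °C → rt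
Reagents that add atoms: ozone, [O-][O+]=O
Why: Chemoselective ozonolysis with reductive work-up: the electron-rich isopropylidene alkene takes up ozone much faster than the ester-conjugated C9=C10 alkene, so one equivalent cleaves only the chain end, frees the C3 aldehyde and leaves the (E)-enoate geometry untouched.

Step 2
Reactants: 3 methyl (2E)-3-methyl-6-oxohex-2-enoate; 4 prenylmagnesium chloride
Product: 7 methyl (2E,6R)-6-hydroxy-3,7,7-trimethylnona-2,8-dienoate, via prenyldiisopinocampheylborane 5 (not isolated), via borinate ester 6 (not isolated)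
Conditions: (−)-Ipc2BOMe, 4, Et2O, −78 → 0 °C; then 3, −78 °C; then MeOH, pH 7 buffer (NaH2PO4/Na2HPO4), 30% H2O2, 0 °C → rt
Reagents that add atoms: (−)-B-methoxydiisopinocampheylborane, COB([C@@H]1C[C@@H]2C[C@H]([C@H]1C)C2(C)C)[C@@H]1C[C@@H]2C[C@H]([C@H]1C)C2(C)C (boron and Ipc groups remain only in 5 and 6)
Why: Brown asymmetric allylboration used as a reverse prenylation: the prenylborane adds through a closed chair Zimmerman–Traxler transition state with allylic transposition, which forms C3–C4 and the quaternary gem-dimethyl C4 with a C5=C6 vinyl group, and the Ipc ligands derived from (+)-α-pinene direct attack to the Si face of the aldehyde to set (R)-C3.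

Step 3
Reactants: 7 methyl (2E,6R)-6-hydroxy-3,7,7-trimethylnona-2,8-dienoate
Product: 8 methyl (2E,6R)-6-(tert-butyldimethylsilyloxy)-3,7,7-trimethylnona-2,8-dienoate
Conditions: TBSOTf, 2,6-lutidine, CH2Cl2, 0 °C
Reagents that add atoms: tert-butyldimethylsilyl triflate, CC(C)(C)[Si](C)(C)OS(=O)(=O)C(F)(F)F
Why: Silyl ether protection: the reactive triflate silylates the neopentyl-type secondary alcohol that the chloride would attack only slowly, and the ether tolerates the boranes, bases, aluminium Lewis acid, hydrides and Grignard reagent still to come.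

Step 4
Reactants: 8 methyl (2E,6R)-6-(tert-butyldimethylsilyloxy)-3,7,7-trimethylnona-2,8-dienoate
Product: 10 methyl (2E,6R)-6-(tert-butyldimethylsilyloxy)-9-hydroxy-3,7,7-trimethylnon-2-enoate, via alkyl-9-BBN adduct 9 (not isolated)
Conditions: 9-BBN (1.5 equiv), THF, rt; then 30% H2O2, aq NaOAc, 0 °C → rt
Reagents that add atoms: 9-borabicyclo[3.3.1]nonane, B1C2CCCC1CCC2 (remains only in 9); hydrogen peroxide, OO
Why: Hydroboration–oxidation: bulky 9-BBN adds anti-Markovnikov to the only monosubstituted alkene, placing boron on terminal C6 away from quaternary C4 and ignoring the trisubstituted electron-poor enoate, and buffered peroxide then exchanges boron for hydroxyl without touching the methyl ester.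

Step 5
Reactants: 10 methyl (2E,6R)-6-(tert-butyldimethylsilyloxy)-9-hydroxy-3,7,7-trimethylnon-2-enoate
Product: 11 methyl (2E,6R)-6-(tert-butyldimethylsilyloxy)-3,7,7-trimethyl-9-oxonon-2-enoate
Conditions: TEMPO (10 mol %), PhI(OAc)2, CH2Cl2, rt
Reagents that add atoms: none
Why: Oxoammonium (TEMPO) oxidation: the nitroxyl/PhI(OAc)2 couple stops at the aldehyde and is inert toward the silyl ether, the enoate and the C3 stereocentre.

Step 6
Reactants: 11 methyl (2E,6R)-6-(tert-butyldimethylsilyloxy)-3,7,7-trimethyl-9-oxonon-2-enoate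
Product: 12 methyl (2E,6R,9E)-6-(tert-butyldimethylsilyloxy)-3,7,7-trimethyl-11-oxoundeca-2,9-dienoate
Conditions: Ph3P=CHCHO (1.3 equiv), toluene, 80 °C
Reagents that add atoms: (triphenylphosphoranylidene)acetaldehyde, O=CC=P(c1ccccc1)(c1ccccc1)c1ccccc1
Why: Wittig olefination with a stabilised ylide: reversible oxaphosphetane formation favours the (E)-enal, which adds C7 and C8 and leaves the C5 methylene as the only γ-position for the dienolate formation that follows.

Step 7
Reactants: 12 methyl (2E,6R,9E)-6-(tert-butyldimethylsilyloxy)-3,7,7-trimethyl-11-oxoundeca-2,9-dienoate; 13 pivaloyl chloride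
Product: 15 methyl (2E,6R,8E,10E)-6-(tert-butyldimethylsilyloxy)-3,7,7-trimethyl-11-(pivaloyloxy)undeca-2,8,10-trienoate, via potassium dienolate 14 (not isolated)
Conditions: KOtBu (1.1 equiv), THF, −78 °C; then 13, −78 → −20 °C
Reagents that add atoms: potassium tert-butoxide, CC(C)(C)[O-].[K+] (potassium remains only in 14)
Why: γ-Deprotonation of an enal and O-acylation of the extended enolate: the C5 hydrogens of the enal are several pK units more acidic than the γ-hydrogens of the enoate, the s-trans enal delivers the (E)-C7=C8 enolate, quaternary C4 forces the (E)-C5=C6 geometry, and the hard potassium dienolate is captured on oxygen by the acid chloride.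

Step 8
Reactants: 15 methyl (2E,6R,8E,10E)-6-(tert-butyldimethylsilyloxy)-3,7,7-trimethyl-11-(pivaloyloxy)undeca-2,8,10-trienoate
Product: 16 methyl (1S,2R,4aS,6R,8aR)-6-(tert-butyldimethylsilyloxy)-2-(pivaloyloxy)-5,5,8a-trimethyl-1,2,4a,5,6,7,8,8a-octahydronaphthalene-1-carboxylate
Conditions: EtAlCl2 (1.5 equiv), CH2Cl2 (0.01 M), −40 °C → rt; aq NaHCO3
Reagents that add atoms: none
Why: Aluminium coordination to the enoate carbonyl lowers the dienophile LUMO so that a concerted, asynchronous, suprafacial [4+2] cycloaddition with the donor-substituted diene forms C5–C10 and C8–C9, the polarity being matched because the oxygen-bearing terminus C8 meets the ester α-carbon C9 and the nucleophilic terminus C5 meets the β-carbon C10. The closest known reaction type is the Lewis-acid-promoted intramolecular Diels–Alder reaction of deca-1,7,9-triene esters that carry a methyl group on the inner dienophile carbon, which gives trans-fused, angularly methylated octalins. Ring B closes by the cycloaddition itself, and ring A closes as the six-membered ring spanned by the C1–C4 tether in a chair-like arrangement. C9 and C10 follow from the (E)-enoate geometry (C11 cis to C20), C5 and C8 from the (E,E)-diene geometry (C4 cis to the pivaloyloxy group), and the relation between the two pairs from the ester-endo approach, which puts H5 trans to C20 and the C8 oxygen cis to C11. The absolute sense comes from C3, whose silyloxy group takes the equatorial site of the chair tether next to the C4 gem-dimethyl group and so offers one diene face to the dienophile. The step needs endo over exo and one diene face over the other: the Lewis acid strengthens the endo preference, the hindered and weakly basic pivalate carbonyl leaves the acid on the enoate, and the C4 gem-dimethyl group favours the folded reactive conformer.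

Step 9
Reactants: 16 the octalin from step 8
Product: 17 methyl (1S,2R,4aS,6R,8aR)-6-(tert-butyldimethylsilyloxy)-2-(pivaloyloxy)-5,5,8a-trimethyldecahydronaphthalene-1-carboxylate
Conditions: H2 (1 atm), 5% Rh/Al2O3, EtOAc, rt
Reagents that add atoms: none
Why: Heterogeneous catalytic hydrogenation: the cis-disubstituted C6=C7 alkene is the only reducible π bond, its face opposite C20 is open, Rh/Al2O3 in a neutral solvent saturates allylic esters with little C–O hydrogenolysis, and no stereocentre is created.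

Step 10
Reactants: 17 the decalin ester pivalate from step 9
Product: 18 (1R,2R,4aS,6R,8aR)-6-(tert-butyldimethylsilyloxy)-1-(hydroxymethyl)-5,5,8a-trimethyldecahydronaphthalen-2-ol
Conditions: LiAlH4 (4 equiv), THF, 0 °C → rt; aq NaOH work-up
Reagents that add atoms: none
Why: Hydride reduction of both esters: LiAlH4 turns the C11 methyl ester into the primary alcohol and cleaves the pivalate to the axial C8 alcohol in one operation, faster than it can act as a base on C9–H, while the silyl ether and all ring stereocentres stay as they are.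

Step 11
Reactants: 18 the 8,11-diol from step 10
Product: 19 (1S,2R,4aS,6R,8aR)-6-(tert-butyldimethylsilyloxy)-2-hydroxy-5,5,8a-trimethyldecahydronaphthalene-1-carbaldehyde
Conditions: TEMPO (10 mol %), PhI(OAc)2 (1.1 equiv), CH2Cl2, rt
Reagents that add atoms: none
Why: Chemoselective oxoammonium (TEMPO) oxidation: the bulky oxoammonium salt oxidises the primary C11 alcohol much faster than the axial secondary C8 alcohol, and the weakly acidic medium avoids dehydration of the β-hydroxy aldehyde and epimerisation of the equatorial C9 substituent.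

Step 12
Reactants: 19 the β-hydroxy aldehyde from step 11
Product: 20 (1S,2R,4aS,6R,8aR)-6-(tert-butyldimethylsilyloxy)-1-ethenyl-5,5,8a-trimethyldecahydronaphthalen-2-ol
Conditions: Ph3PCH3Br (3.5 equiv), KOtBu (3.2 equiv), THF, 0 °C; then 19, −78 → 0 °C
Reagents that add atoms: methyltriphenylphosphonium bromide, C[P+](c1ccccc1)(c1ccccc1)c1ccccc1.[Br-]
Why: Wittig methylenation: excess non-stabilised ylide first turns the C8 hydroxyl into its alkoxide, a poor leaving group that blocks β-elimination, and then methylenates the aldehyde at low temperature to add C12 with C9 unchanged.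

Step 13
Reactants: 21 ethyl but-2-ynoate
Product: 22 ethyl (2Z)-3-iodobut-2-enoate
Conditions: NaI, AcOH, 110 °C
Reagents that add atoms: sodium iodide, [Na+].[I-]
Why: Conjugate hydroiodination of an ynoate: iodide adds to the β-carbon and the allenolate is protonated anti to iodine, so iodine ends up cis to the ester and the geometry needed for C13=C14 is fixed in a small fragment.

Step 14
Reactants: 20 the C9-vinyl alcohol from step 12; 22 ethyl (2Z)-3-iodobut-2-enoate
Product: 24 ethyl (3R,5S,8R,9S,10R,13Z)-3-(tert-butyldimethylsilyloxy)-8-hydroxy-17-norlabd-13-en-15-oate, via alkyl-9-BBN adduct 23 (not isolated)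
Conditions: 20, 9-BBN (2.5 equiv), THF, rt → 45 °C; then 22, Pd(dppf)Cl2 (5 mol %), AsPh3, Cs2CO3, DMF/H2O, rt
Reagents that add atoms: 9-borabicyclo[3.3.1]nonane, B1C2CCCC1CCC2 (remains only in 23)
Why: Hydroboration followed by B-alkyl Suzuki–Miyaura coupling: 9-BBN places boron on terminal C12, and zerovalent palladium formed from Pd(dppf)Cl2 joins C12 to C13 with retention of the iodoalkene geometry, which installs the whole (13Z)-enoate chain in one flask while excess borane covers the C8 hydroxyl until the aqueous base releases it.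

Step 15
Reactants: 24 the 8-hydroxy ester from step 14
Product: 25 ethyl (3R,5S,9S,10R,13Z)-3-(tert-butyldimethylsilyloxy)-8-oxo-17-norlabd-13-en-15-oate
Conditions: DMP, CH2Cl2, rt
Reagents that add atoms: none
Why: Dess–Martin oxidation: the periodinane converts the hindered axial C8 alcohol into the ketone under near-neutral conditions, so the equatorial (thermodynamically preferred) C9 side chain, the (Z)-enoate and the silyl ether are not disturbed.

Step 16
Reactants: 25 the C8 ketone from step 15
Product: 27 ethyl (3R,5S,8R,9S,10R,13Z)-3-(tert-butyldimethylsilyloxy)-8,17-dihydroxylabd-13-en-15-oate, via silylmethyl carbinol 26 (not isolated)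
Conditions: ClMgCH2SiMe2(OiPr) (3 equiv, from ClCH2SiMe2(OiPr) and Mg), LaCl3·2LiCl (30 mol %), THF, −40 → 0 °C; aq NH4Cl; crude 26, 30% H2O2, KF, KHCO3, THF/MeOH, rt
Reagents that add atoms: (isopropoxydimethylsilyl)methylmagnesium chloride, CC(C)O[Si](C)(C)C[Mg]Cl; hydrogen peroxide, OO
Why: Grignard addition of a hydroxymethyl anion equivalent followed by Tamao–Fleming oxidation: axial approach to the C8 ketone is blocked by the syn-axial C20 methyl, so the weakly basic silylmethyl reagent attacks equatorially to give the axial 8-OH cis to C20 and equatorial C17, it reacts with the ketone faster than with the hindered conjugated ester at low temperature, and the C–Si bond is then oxidised to C–OH.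

Step 17
Reactants: 27 the 8,17-diol ester from step 16
Product: 28 (3R,5S,8R,9S,10R,13Z)-3-(tert-butyldimethylsilyloxy)-8,17-dihydroxylabd-13-en-15-oic acid
Conditions: LiOH, THF/MeOH/H2O, 45 °C; then 1 M HCl to pH 3
Reagents that add atoms: lithium hydroxide, [Li+].[OH-]
Why: Saponification: hydroxide cleaves the ethyl ester by acyl substitution, a path that does not isomerise the (Z)-alkene, and it is run before the base-sensitive α-hydroxy aldehyde exists.

Step 18
Reactants: 28 the diol acid from step 17
Product: 29 (3R,5S,8R,9S,10R,13Z)-3-(tert-butyldimethylsilyloxy)-8-hydroxy-17-oxolabd-13-en-15-oic acid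
Conditions: IBX (1.5 equiv), DMSO, rt
Reagents that add atoms: none
Why: IBX oxidation: the hypervalent iodine reagent oxidises the primary C17 alcohol of the 1,2-diol to the aldehyde without glycol cleavage or over-oxidation, cannot oxidise the tertiary C8 alcohol and tolerates the free acid.

Step 19
Reactants: 29 the silyl-protected aldehyde acid from step 18
Product: 30 (3R,5S,8R,9S,10R,13Z)-3,8-dihydroxy-17-oxolabd-13-en-15-oic acid (CNP0273710.1)
Conditions: 48% aq HF, MeCN, 0 °C → rt
Reagents that add atoms: none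
Why: Acidic fluoride desilylation: HF removes the hindered C3 silyl ether while avoiding basic media that could trigger α-ketol rearrangement of the non-enolisable α-hydroxy aldehyde, and the carbinol C8 next to the formyl group resists ionisation.

Compound list
1 | methyl geranate, methyl (2E)-3,7-dimethylocta-2,6-dienoate | COC(=O)/C=C(\C)CCC=C(C)C | starting material
2 | methyl (2E)-5-(5,5-dimethyl-1,2,4-trioxolan-3-yl)-3-methylpent-2-enoate (secondary ozonide, not isolated) | COC(=O)/C=C(\C)CCC1OOC(C)(C)O1 | intermediate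
3 | methyl (2E)-3-methyl-6-oxohex-2-enoate | COC(=O)/C=C(\C)CCC=O | intermediate
4 | prenylmagnesium chloride (3-methylbut-2-enylmagnesium chloride) | CC(C)=CC[Mg]Cl | starting material
5 | B-(3-methylbut-2-enyl)diisopinocampheylborane, Ipc groups from (+)-α-pinene (not isolated) | CC(C)=CCB([C@@H]1C[C@@H]2C[C@H]([C@H]1C)C2(C)C)[C@@H]1C[C@@H]2C[C@H]([C@H]1C)C2(C)C | intermediate
6 | diisopinocampheylborinate ester of 7, C3–O–B(Ipc)2 (not isolated) | COC(=O)/C=C(\C)CC[C@@H](OB([C@@H]1C[C@@H]2C[C@H]([C@H]1C)C2(C)C)[C@@H]1C[C@@H]2C[C@H]([C@H]1C)C2(C)C)C(C)(C)C=C | intermediate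
7 | methyl (2E,6R)-6-hydroxy-3,7,7-trimethylnona-2,8-dienoate | COC(=O)/C=C(\C)CC[C@@H](O)C(C)(C)C=C | intermediate
8 | methyl (2E,6R)-6-(tert-butyldimethylsilyloxy)-3,7,7-trimethylnona-2,8-dienoate | COC(=O)/C=C(\C)CC[C@@H](O[Si](C)(C)C(C)(C)C)C(C)(C)C=C | intermediate
9 | 9-BBN adduct of 8, boron on the chain terminus (labdane C6) (not isolated) | COC(=O)/C=C(\C)CC[C@@H](O[Si](C)(C)C(C)(C)C)C(C)(C)CCB1C2CCCC1CCC2 | intermediate
10 | methyl (2E,6R)-6-(tert-butyldimethylsilyloxy)-9-hydroxy-3,7,7-trimethylnon-2-enoate | COC(=O)/C=C(\C)CC[C@@H](O[Si](C)(C)C(C)(C)C)C(C)(C)CCO | intermediate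
11 | methyl (2E,6R)-6-(tert-butyldimethylsilyloxy)-3,7,7-trimethyl-9-oxonon-2-enoate | COC(=O)/C=C(\C)CC[C@@H](O[Si](C)(C)C(C)(C)C)C(C)(C)CC=O | intermediate
12 | methyl (2E,6R,9E)-6-(tert-butyldimethylsilyloxy)-3,7,7-trimethyl-11-oxoundeca-2,9-dienoate | COC(=O)/C=C(\C)CC[C@@H](O[Si](C)(C)C(C)(C)C)C(C)(C)C/C=C/C=O | intermediate
13 | pivaloyl chloride | CC(C)(C)C(=O)Cl | starting material
14 | potassium (8E,10E)-dienolate of 12 (not isolated) | COC(=O)/C=C(\C)CC[C@@H](O[Si](C)(C)C(C)(C)C)C(C)(C)/C=C/C=C/[O-].[K+] | intermediate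
15 | methyl (2E,6R,8E,10E)-6-(tert-butyldimethylsilyloxy)-3,7,7-trimethyl-11-(pivaloyloxy)undeca-2,8,10-trienoate | COC(=O)/C=C(\C)CC[C@@H](O[Si](C)(C)C(C)(C)C)C(C)(C)/C=C/C=C/OC(=O)C(C)(C)C | intermediate
16 | methyl (1S,2R,4aS,6R,8aR)-6-(tert-butyldimethylsilyloxy)-2-(pivaloyloxy)-5,5,8a-trimethyl-1,2,4a,5,6,7,8,8a-octahydronaphthalene-1-carboxylate (trans-fused; labdane 3R,5S,8R,9S,10R; C6=C7 alkene) | COC(=O)[C@H]1[C@]2(C)CC[C@@H](O[Si](C)(C)C(C)(C)C)C(C)(C)[C@H]2C=C[C@H]1OC(=O)C(C)(C)C | intermediate
17 | methyl (1S,2R,4aS,6R,8aR)-6-(tert-butyldimethylsilyloxy)-2-(pivaloyloxy)-5,5,8a-trimethyldecahydronaphthalene-1-carboxylate | COC(=O)[C@H]1[C@]2(C)CC[C@@H](O[Si](C)(C)C(C)(C)C)C(C)(C)[C@H]2CC[C@H]1OC(=O)C(C)(C)C | intermediate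
18 | (1R,2R,4aS,6R,8aR)-6-(tert-butyldimethylsilyloxy)-1-(hydroxymethyl)-5,5,8a-trimethyldecahydronaphthalen-2-ol (axial 8-OH, equatorial C11H2OH) | OC[C@H]1[C@]2(C)CC[C@@H](O[Si](C)(C)C(C)(C)C)C(C)(C)[C@H]2CC[C@H]1O | intermediate
19 | (1S,2R,4aS,6R,8aR)-6-(tert-butyldimethylsilyloxy)-2-hydroxy-5,5,8a-trimethyldecahydronaphthalene-1-carbaldehyde | O=C[C@H]1[C@]2(C)CC[C@@H](O[Si](C)(C)C(C)(C)C)C(C)(C)[C@H]2CC[C@H]1O | intermediate
20 | (1S,2R,4aS,6R,8aR)-6-(tert-butyldimethylsilyloxy)-1-ethenyl-5,5,8a-trimethyldecahydronaphthalen-2-ol | C=C[C@H]1[C@]2(C)CC[C@@H](O[Si](C)(C)C(C)(C)C)C(C)(C)[C@H]2CC[C@H]1O | intermediate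
21 | ethyl but-2-ynoate | CCOC(=O)C#CC | starting material
22 | ethyl (2Z)-3-iodobut-2-enoate (iodine cis to the ester) | C/C(I)=C/C(=O)OCC | intermediate
23 | 9-BBN adduct of 20, boron on C12, drawn with the 8-OH free (not isolated) | C1CC2CCCC(C1)B2CC[C@H]1[C@]2(C)CC[C@@H](O[Si](C)(C)C(C)(C)C)C(C)(C)[C@H]2CC[C@H]1O | intermediate
24 | ethyl (3R,5S,8R,9S,10R,13Z)-3-(tert-butyldimethylsilyloxy)-8-hydroxy-17-norlabd-13-en-15-oate | C/C(=C/C(=O)OCC)CC[C@H]1[C@]2(C)CC[C@@H](O[Si](C)(C)C(C)(C)C)C(C)(C)[C@H]2CC[C@H]1O | intermediate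
25 | ethyl (3R,5S,9S,10R,13Z)-3-(tert-butyldimethylsilyloxy)-8-oxo-17-norlabd-13-en-15-oate | C/C(=C/C(=O)OCC)CC[C@H]1[C@]2(C)CC[C@@H](O[Si](C)(C)C(C)(C)C)C(C)(C)[C@H]2CCC1=O | intermediate
26 | ethyl (3R,5S,8R,9S,10R,13Z)-3-(tert-butyldimethylsilyloxy)-8-hydroxy-17-(isopropoxydimethylsilyl)labd-13-en-15-oate (not isolated) | C/C(=C/C(=O)OCC)CC[C@H]1[C@]2(C)CC[C@@H](O[Si](C)(C)C(C)(C)C)C(C)(C)[C@H]2CC[C@]1(O)C[Si](C)(C)OC(C)C | intermediate
27 | ethyl (3R,5S,8R,9S,10R,13Z)-3-(tert-butyldimethylsilyloxy)-8,17-dihydroxylabd-13-en-15-oate | C/C(=C/C(=O)OCC)CC[C@H]1[C@]2(C)CC[C@@H](O[Si](C)(C)C(C)(C)C)C(C)(C)[C@H]2CC[C@]1(O)CO | intermediate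
28 | (3R,5S,8R,9S,10R,13Z)-3-(tert-butyldimethylsilyloxy)-8,17-dihydroxylabd-13-en-15-oic acid | C/C(=C/C(=O)O)CC[C@H]1[C@]2(C)CC[C@@H](O[Si](C)(C)C(C)(C)C)C(C)(C)[C@H]2CC[C@]1(O)CO | intermediate
29 | (3R,5S,8R,9S,10R,13Z)-3-(tert-butyldimethylsilyloxy)-8-hydroxy-17-oxolabd-13-en-15-oic acid | C/C(=C/C(=O)O)CC[C@H]1[C@]2(C)CC[C@@H](O[Si](C)(C)C(C)(C)C)C(C)(C)[C@H]2CC[C@]1(O)C=O | intermediate
30 | (3R,5S,8R,9S,10R,13Z)-3,8-dihydroxy-17-oxolabd-13-en-15-oic acid, CNP0273710.1 | C/C(=C/C(=O)O)CC[C@H]1[C@]2(C)CC[C@@H](O)C(C)(C)[C@H]2CC[C@]1(O)C=O | target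

Total step count: 19.
Longest linear sequence: 18 steps (steps 1–12 and 14–19). Step 13 is a one-step side branch.

Steps most likely to fail

Step 8. The trisubstituted enoate may cycloadd too slowly. Ionisation of the dienyl or allylic pivalate by the aluminium Lewis acid, exo approach, or reaction through the tether conformer with an axial silyloxy group could then take over. The fallback sets out from 12 and comes back at 18. It activates the diene instead of the dienophile and uses no Lewis acid.
- Soft enolisation of 12 (TESOTf, Et3N, Et2O, 0 °C) should give the (8E,10E)-triethylsilyl dienol ether F1, a much stronger donor diene.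
- Heating in toluene (BHT, sealed tube, about 170 °C) should close both rings to the 8-triethylsilyloxy octalin F2.
- Hydrogenation (H2, 5% Rh/Al2O3) gives the decalin ester F3, and LiAlH4 gives the primary alcohol F4.
- PPTS in MeOH then removes only the more labile triethylsilyl group to give diol 18.

Step 7. Strong-base dienolate formation may suffer from incomplete control of the C5=C6 and C7=C8 geometry. It may also suffer from C-acylation at C7 or from competing deprotonation of the enoate. The fallback sets out from 12 and comes back at 15. It separates enolisation from acylation.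
- Soft enolisation through the O-silylated oxocarbenium ion (TMSOTf, Et3N, Et2O, 0 °C) needs no strong base and should give the trimethylsilyl dienol ether F5, used crude.
- Fluoride-catalysed silicon-to-acyl exchange with pivaloyl fluoride (Bu4NF, 5 mol %, THF, −78 → 0 °C) then acylates the liberated dienolate on oxygen only, giving 15.

Step 16. Addition to the hindered C8 ketone may be slow enough that attack on, or γ-deprotonation of, the unsaturated ester side chain competes. That would cause loss of the ester or erosion of the (13Z) geometry. The fallback sets out from 20 and comes back at 27. It installs C17 before any ester is present.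
- DMP oxidation of 20 gives the C9-vinyl ketone F6.
- The same silylmethyl Grignard reagent with LaCl3·2LiCl, which suppresses enolisation of this β,γ-unsaturated ketone, adds equatorially to give the silylmethyl carbinol F7.
- H2O2/KF/KHCO3 gives the vinyl 8,17-diol F8.
- Excess 9-BBN gives the C12 borane F9, and Suzuki–Miyaura coupling with 22 (Pd(dppf)Cl2, AsPh3, Cs2CO3, DMF/H2O) gives 27.

Further compounds
F1 | step 8 | methyl (2E,6R,8E,10E)-6-(tert-butyldimethylsilyloxy)-3,7,7-trimethyl-11-(triethylsilyloxy)undeca-2,8,10-trienoate | COC(=O)/C=C(\C)CC[C@@H](O[Si](C)(C)C(C)(C)C)C(C)(C)/C=C/C=C/O[Si](CC)(CC)CC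
F2 | step 8 | methyl (1S,2R,4aS,6R,8aR)-6-(tert-butyldimethylsilyloxy)-5,5,8a-trimethyl-2-(triethylsilyloxy)-1,2,4a,5,6,7,8,8a-octahydronaphthalene-1-carboxylate | COC(=O)[C@H]1[C@]2(C)CC[C@@H](O[Si](C)(C)C(C)(C)C)C(C)(C)[C@H]2C=C[C@H]1O[Si](CC)(CC)CC
F3 | step 8 | methyl (1S,2R,4aS,6R,8aR)-6-(tert-butyldimethylsilyloxy)-5,5,8a-trimethyl-2-(triethylsilyloxy)decahydronaphthalene-1-carboxylate | COC(=O)[C@H]1[C@]2(C)CC[C@@H](O[Si](C)(C)C(C)(C)C)C(C)(C)[C@H]2CC[C@H]1O[Si](CC)(CC)CC
F4 | step 8 | [(1R,2R,4aS,6R,8aR)-6-(tert-butyldimethylsilyloxy)-5,5,8a-trimethyl-2-(triethylsilyloxy)decahydronaphthalen-1-yl]methanol | OC[C@H]1[C@]2(C)CC[C@@H](O[Si](C)(C)C(C)(C)C)C(C)(C)[C@H]2CC[C@H]1O[Si](CC)(CC)CC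
F5 | step 7 | methyl (2E,6R,8E,10E)-6-(tert-butyldimethylsilyloxy)-3,7,7-trimethyl-11-(trimethylsilyloxy)undeca-2,8,10-trienoate | COC(=O)/C=C(\C)CC[C@@H](O[Si](C)(C)C(C)(C)C)C(C)(C)/C=C/C=C/O[Si](C)(C)C
F6 | step 16 | (1S,4aS,6R,8aR)-6-(tert-butyldimethylsilyloxy)-1-ethenyl-5,5,8a-trimethyloctahydronaphthalen-2(1H)-one | C=C[C@H]1[C@]2(C)CC[C@@H](O[Si](C)(C)C(C)(C)C)C(C)(C)[C@H]2CCC1=O
F7 | step 16 | (1S,2R,4aS,6R,8aR)-6-(tert-butyldimethylsilyloxy)-1-ethenyl-2-[(isopropoxydimethylsilyl)methyl]-5,5,8a-trimethyldecahydronaphthalen-2-ol | C=C[C@H]1[C@]2(C)CC[C@@H](O[Si](C)(C)C(C)(C)C)C(C)(C)[C@H]2CC[C@]1(O)C[Si](C)(C)OC(C)C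
F8 | step 16 | (1S,2R,4aS,6R,8aR)-6-(tert-butyldimethylsilyloxy)-1-ethenyl-2-(hydroxymethyl)-5,5,8a-trimethyldecahydronaphthalen-2-ol | C=C[C@H]1[C@]2(C)CC[C@@H](O[Si](C)(C)C(C)(C)C)C(C)(C)[C@H]2CC[C@]1(O)CO
F9 | step 16 | 9-BBN adduct of F8, boron on C12, drawn with both hydroxyls free | C1CC2CCCC(C1)B2CC[C@H]1[C@]2(C)CC[C@@H](O[Si](C)(C)C(C)(C)C)C(C)(C)[C@H]2CC[C@]1(O)CO
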